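More time at heat need not mean more target: Tuesday's target stood at 23.9% after 4.00 min and had fallen to 15.9% by 8.00 min.

| setting | Saturday's | Tuesday's | red | ochre | violet | teal |
|---|---|---|---|---|---|---|
| substrate | 10 mM | 10 mM | 10 mM | 10 mM | 10 mM | 10 mM |
| coupling partner | 1.5 equiv | 1.5 equiv | 1.50 equiv | 1.50 equiv | 1.50 equiv | 1.50 equiv |
| free catalyst | 0.5 mol% | 2 mol% | 1 mol% | 1 mol% | 1 mol% | 1 mol% |
| temperature | 35 °C | 70 °C | 100 °C | 60 °C | 80 °C | 40 °C |
| remark | run made earlier | run made earlier |  |  |  |  |
| time |  |  | 3.0 min | 3.0 min | 3.0 min | 3.0 min |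

- Saturday's (time / min: target / %, substrate / %): 4.00: 1.2, 99.1; 6.00: 1.1, 97.8; 12.0: 2.6, 96.3; 25.0: 6.1, 93.6; 50.0: 8.7, 87.1
- Tuesday's (time / min: target / %, substrate / %): 0.667: 10.8, 87.9; 1.00: 15.1, 82.3; 2.00: 23.0, 65.7; 4.00: 23.9, 39.8; 8.00: 15.9, 11.0

(standard deviation of a reading: 0.3 percentage points)

1. the flask that comes out highest in amount of target, in percent of the substrate charged, or "all alike" when all lie within 1.5 percentage points (red / ochre / violet / teal / all alike)
2. target at the end, in percent of the substrate charged, red
3. target at the end, in percent of the substrate charged, ochre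
4. target at the end, in percent of the substrate charged, violet
5. target at the end, in percent of the substrate charged, teal

- the numbers in the tables scatter with a standard deviation of 0.3 percentage points

My own reckoning began with target made per unit of catalyst and per minute, read while target was still rising. Tuesday's first reading gave 16.6 times the value from Saturday's reading at 25.0 min, which as an Arrhenius law means 70.6 kJ mol⁻¹. Teal's 3.0 min then scales by its loading and this temperature factor to 0.140 min. That figure is the Tuesday-equivalent time: the minutes of Tuesday's run that do the work of a flask's time, assuming rate proportional to catalyst.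

The same scaling gave ochre 0.714 min, violet 3.02 min and red 11.0 min. Violet's equivalent time lay between the times of Tuesday's two highest readings, and red's lay past Tuesday's last reading, so I chose violet. Tuesday's first slope put teal at 2.27%.

The forecast named violet, with red 8.5%, ochre 10.8%, violet 23.5% and teal 2.3%, on the ground that “80 °C for 3 min is about Tuesday at 3 min, near the peak”.

The flasks gave red 10.8%, ochre 11.4%, violet 18.9% and teal 2.19%, so violet came out highest, though below Tuesday's readings on either side of its equivalent time.

    coupling partner + free catalyst → catalyst intermediate A (k = 264 M⁻¹ s⁻¹, Ea = 42.0 kJ mol⁻¹)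
    catalyst intermediate A → by-product + catalyst intermediate B (k = 1.61 s⁻¹, Ea = 85.0 kJ mol⁻¹)
    substrate + catalyst intermediate B → catalyst intermediate C (k = 59.3 M⁻¹ s⁻¹, Ea = 53.0 kJ mol⁻¹)
    catalyst intermediate C → free catalyst + target (k = 1.43 s⁻¹, Ea = 84.0 kJ mol⁻¹)
    coupling partner + free catalyst + target → free catalyst + over-reaction product (k = 755 M⁻² s⁻¹, Ea = 42.0 kJ mol⁻¹)
    target + by-product → side product (k = 5.82 M⁻¹ s⁻¹, Ea = 59.0 kJ mol⁻¹)
    (constants at 80 °C)

Teal's 0.140 min had given 2.27%, and teal gave 2.19%. The neighbouring flask, teal with 4 mol% of free catalyst, scales to 0.561 min, hence 9.09%, and it gave 8.46%. After 3.00 min, catalyst intermediates A and C were the main resting states in teal, at 35.3% and 38.0% of the catalyst charged, and the neighbouring flask held them at 34.6% and 37.2%.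

(All runs come from a simulation with made-up constants; the scatter is artificial.)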